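**Plan**
- Cuts, in retrosynthetic order: the C7–O galloyl ester; the C5–O benzyl ether (made by fluoride displacement); the pyran bond O1–C8a; the C4–C4a bond (aryllithium plus epoxide CH2); the epoxide of an aryl vinyl carbinol made from the ring B aldehyde.
- Forward: ring B aldehyde → vinyl carbinol → erythro epoxy alcohol → silyl ether. 3,5-Difluorophenol MOM ether is lithiated between its fluorines and opens the epoxide (C4–C4a). Base then moves the silyl group from the C2 oxygen to the C3 oxygen, and the freed C2 alkoxide closes ring C on a C–F carbon (O1–C8a). The second fluorine is replaced by benzyloxide, acid frees O7 and O3, O7 is galloylated, and hydrogenolysis ends the route.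
- Enabling feature: in ring A the two oxygens O5 and O7 are meta to C8a and to each other. A 2,6-difluoro-4-alkoxyphenyl ring, whose two C–F carbons flank C4a and are equivalent, can therefore stand in for ring A. Whichever C–F carbon the C2 alkoxide attacks becomes C8a, and the other remains as the C5 oxygen site, already distinct from O7. The vicinal C2–O/C3–O pair lets one silyl group serve both oxygens in turn.
- Stereochemistry: both centres come from the Sharpless kinetic resolution/epoxidation. Neither is a reacting centre afterwards (epoxide opened at CH2, ring closure at an aryl carbon), so the anti (1S,2R) array becomes 2,3-trans (2S,3R).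

Key step: step 6

Remark: the SMILES is read as the 2,3-trans (2S,3R) flavan-3-ol 7-O-gallate, (−)-gallocatechin 7-O-gallate. Flavan numbering (O1, C2, C3, C4, C4a, C5 to C8, C8a; rings A, B, C) is used for the chromans and for the corresponding atoms of the open-chain precursors.

**Route**

Step 1
Reactants: 1 3,4,5-tris(benzyloxy)benzaldehyde
Product: 2 rac-1-[3,4,5-tris(benzyloxy)phenyl]prop-2-en-1-ol
Conditions: vinylMgBr, THF, −78 to 0 °C; then H2O/NH4Cl work-up
Reagents that add atoms: vinylmagnesium bromide, C=C[Mg]Br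
Why: Grignard 1,2-addition to a non-enolisable aryl aldehyde should give the allylic alcohol cleanly; it is made racemic on purpose because step 2 resolves it.

Step 2
Reactants: 2 rac-1-[3,4,5-tris(benzyloxy)phenyl]prop-2-en-1-ol
Product: 3 (S)-[(2R)-oxiran-2-yl][3,4,5-tris(benzyloxy)phenyl]methanol
Conditions: Ti(OiPr)4, L-(+)-DIPT, t-BuOOH (0.6 equiv), 4 Å MS, CH2Cl2, −20 °C
Reagents that add atoms: tert-butyl hydroperoxide, CC(C)(C)OO
Why: Sharpless kinetic resolution (titanium tartrate epoxidation of a secondary allylic alcohol): with L-(+)-DIPT the (R)-enantiomer of 2 should be epoxidised far faster than the (S)-enantiomer and on the face that gives the erythro product, so the reagent sets both stereocentres of 3 (carbinol S by enantiomer selection, oxirane R by face selection), and the unreacted (S)-alcohol is separated by chromatography.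

Step 3
Reactants: 3 (S)-[(2R)-oxiran-2-yl][3,4,5-tris(benzyloxy)phenyl]methanol
Product: 4 tert-butyldimethyl{(S)-[(2R)-oxiran-2-yl][3,4,5-tris(benzyloxy)phenyl]methoxy}silane
Conditions: TBSCl, imidazole, DMF, rt
Reagents that add atoms: tert-butyldimethylsilyl chloride, CC(C)(C)[Si](C)(C)Cl
Why: Imidazole-promoted silylation of a secondary alcohol masks the benzylic hydroxyl for the Lewis-acid-promoted coupling without touching the epoxide or either stereocentre.

Step 4
Reactants: 5 3,5-difluorophenol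
Product: 6 1,3-difluoro-5-(methoxymethoxy)benzene
Conditions: MOMCl, i-Pr2NEt, CH2Cl2, 0 °C to rt
Reagents that add atoms: chloromethyl methyl ether, COCCl
Why: Williamson-type O-alkylation of the phenol gives an acetal that is stable to organolithiums and alkoxides and can later be removed by acid in the presence of benzyl ethers.

Step 5
Reactants: 6 1,3-difluoro-5-(methoxymethoxy)benzene; 4 tert-butyldimethyl{(S)-[(2R)-oxiran-2-yl][3,4,5-tris(benzyloxy)phenyl]methoxy}silane
Product: 8 (1S,2R)-1-[(tert-butyldimethylsilyl)oxy]-3-[2,6-difluoro-4-(methoxymethoxy)phenyl]-1-[3,4,5-tris(benzyloxy)phenyl]propan-2-ol, via [2,6-difluoro-4-(methoxymethoxy)phenyl]lithium 7 (not isolated)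
Conditions: 6, n-BuLi, THF, −78 °C; then 4, BF3·OEt2, −78 °C; aq NaHCO3
Reagents that add atoms: none
Why: Directed ortho-lithiation at the C–H flanked by both fluorines (the most acidic site of 6), then BF3-promoted SN2 opening of the terminal epoxide at its CH2 carbon, forms the C4–C4a bond; neither stereocentre is a reacting centre, so the erythro array of 4 is carried into 8.

Step 6
Reactants: 8 (1S,2R)-1-[(tert-butyldimethylsilyl)oxy]-3-[2,6-difluoro-4-(methoxymethoxy)phenyl]-1-[3,4,5-tris(benzyloxy)phenyl]propan-2-ol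
Product: 11 (2S,3R)-3-[(tert-butyldimethylsilyl)oxy]-5-fluoro-7-(methoxymethoxy)-2-[3,4,5-tris(benzyloxy)phenyl]chromane, via C3 potassium alkoxide 9 (not isolated), via silyl-shifted C2 potassium alkoxide 10 (not isolated)
Conditions: KH, 18-crown-6, THF, 0 to 40 °C
Reagents that add atoms: none
Why: KH deprotonates the C3 hydroxyl of 8 to alkoxide 9, whose silyl group moves to the neighbouring oxygen through a five-membered pentacoordinate siliconate (base-induced 1,2-O-to-O silyl migration, an established equilibrium of vicinal diol monosilyl ethers); this unmasks the benzylic C2 alkoxide 10, which adds to one C–F carbon of ring A and expels fluoride from the Meisenheimer-type adduct (addition–elimination SNAr). The closest known reaction type is the alkoxide SNAr pyran closure of non-activated fluoroarenes that carry only meta fluorine or alkoxy substituents, a known way to form the O1–C8a bond of flavans. Ring C closes in a 6-exo-trig sense: the oxygen attacks the sp2 C–F carbon and the charge is taken up by the ring A π system, which the meta fluorine and the meta OMOM group stabilise inductively without donating into the attacked carbon. No new stereocentre is formed, and both existing centres keep their configuration because only Si–O and aryl C–O bonds change, so the anti (1S,2R) array of 8 becomes the 2,3-trans (2S,3R) array of 11. The step needs ring-size selectivity (chroman from 10, not 2,3-dihydrobenzofuran from 9), and geometry should secure it: the two-atom tether of 9 cannot place its oxygen over the C–F carbon at the near-perpendicular angle that SNAr addition requires, the three-atom tether of 10 can, and the two alkoxides interconvert quickly (Curtin–Hammett). There is no choice to make between the fluorines, which are equivalent by rotation about the aryl–CH2 bond; the one not used stays as the future C5 oxygen site, distinct from the C7 OMOM group.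

Step 7
Reactants: 11 (2S,3R)-3-[(tert-butyldimethylsilyl)oxy]-5-fluoro-7-(methoxymethoxy)-2-[3,4,5-tris(benzyloxy)phenyl]chromane
Product: 12 (2S,3R)-5-(benzyloxy)-3-[(tert-butyldimethylsilyl)oxy]-7-(methoxymethoxy)-2-[3,4,5-tris(benzyloxy)phenyl]chromane
Conditions: BnOH, NaH, NMP, 120 °C
Reagents that add atoms: benzyl alcohol, OCc1ccccc1
Why: Intermolecular SNAr (addition–elimination) of sodium benzyloxide at the remaining C–F carbon, which is meta to both ring oxygens so that they do not donate into the attacked carbon (the reactivity that allows stepwise alkoxide substitution of 1,3,5-trifluorobenzene); the stereocentres carry no acidic hydrogen, and a silyl ether lost at this temperature would only anticipate step 8.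

Step 8
Reactants: 12 (2S,3R)-5-(benzyloxy)-3-[(tert-butyldimethylsilyl)oxy]-7-(methoxymethoxy)-2-[3,4,5-tris(benzyloxy)phenyl]chromane
Product: 13 (2S,3R)-5-(benzyloxy)-2-[3,4,5-tris(benzyloxy)phenyl]chromane-3,7-diol
Conditions: HCl (conc., cat.), MeOH/THF, 45 °C
Reagents that add atoms: none
Why: Acid-catalysed methanolysis of the aryl MOM acetal and of the secondary silyl ether frees O7 and O3 in one operation, while the benzyl ethers and the flavan stereocentres are stable to dilute methanolic HCl.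

Step 9
Reactants: 13 (2S,3R)-5-(benzyloxy)-2-[3,4,5-tris(benzyloxy)phenyl]chromane-3,7-diol; 14 3,4,5-tris(benzyloxy)benzoic acid
Product: 16 (2S,3R)-5-(benzyloxy)-3-hydroxy-2-[3,4,5-tris(benzyloxy)phenyl]chroman-7-yl 3,4,5-tris(benzyloxy)benzoate, via 3,4,5-tris(benzyloxy)benzoyl chloride 15 (not isolated)
Conditions: 14, (COCl)2, DMF (cat.), CH2Cl2, rt, then evaporation; then 13, Et3N, CH2Cl2, −20 to 0 °C
Reagents that add atoms: none
Why: Chemoselective phenol O-acylation of Schotten–Baumann type (amine base, no acyl-transfer catalyst): the C7 phenol, activated by Et3N, should be acylated by the freshly made acid chloride much faster than the neutral, hindered C3 alcohol, as in the selective aroylation of the phenolic hydroxyl of phenolic steroids that also carry a secondary alcohol.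

Step 10
Reactants: 16 (2S,3R)-5-(benzyloxy)-3-hydroxy-2-[3,4,5-tris(benzyloxy)phenyl]chroman-7-yl 3,4,5-tris(benzyloxy)benzoate
Product: 17 (2S,3R)-3,5-dihydroxy-2-(3,4,5-trihydroxyphenyl)chroman-7-yl 3,4,5-trihydroxybenzoate
Conditions: H2 (1 atm), Pd(OH)2/C, THF/EtOAc, rt
Reagents that add atoms: none
Why: Catalytic hydrogenolysis of all seven benzyl ethers in a neutral, non-nucleophilic solvent should leave the aryl ester, the C2–O1 bond and both stereocentres intact and give the target.

**Compound list**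
1 | 3,4,5-tris(benzyloxy)benzaldehyde | O=Cc1cc(OCc2ccccc2)c(OCc2ccccc2)c(OCc2ccccc2)c1 | starting material
2 | rac-1-[3,4,5-tris(benzyloxy)phenyl]prop-2-en-1-ol | C=CC(O)c1cc(OCc2ccccc2)c(OCc2ccccc2)c(OCc2ccccc2)c1 | intermediate
3 | (S)-[(2R)-oxiran-2-yl][3,4,5-tris(benzyloxy)phenyl]methanol | O[C@@H](c1cc(OCc2ccccc2)c(OCc2ccccc2)c(OCc2ccccc2)c1)[C@H]1CO1 | intermediate
4 | tert-butyldimethyl{(S)-[(2R)-oxiran-2-yl][3,4,5-tris(benzyloxy)phenyl]methoxy}silane | CC(C)(C)[Si](C)(C)O[C@@H](c1cc(OCc2ccccc2)c(OCc2ccccc2)c(OCc2ccccc2)c1)[C@H]1CO1 | intermediate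
5 | 3,5-difluorophenol | Oc1cc(F)cc(F)c1 | starting material
6 | 1,3-difluoro-5-(methoxymethoxy)benzene | COCOc1cc(F)cc(F)c1 | intermediate
7 | [2,6-difluoro-4-(methoxymethoxy)phenyl]lithium | [Li]c1c(F)cc(OCOC)cc1F | intermediate
8 | (1S,2R)-1-[(tert-butyldimethylsilyl)oxy]-3-[2,6-difluoro-4-(methoxymethoxy)phenyl]-1-[3,4,5-tris(benzyloxy)phenyl]propan-2-ol | CC(C)(C)[Si](C)(C)O[C@@H](c1cc(OCc2ccccc2)c(OCc2ccccc2)c(OCc2ccccc2)c1)[C@H](O)Cc1c(F)cc(OCOC)cc1F | intermediate
9 | potassium (1S,2R)-1-[(tert-butyldimethylsilyl)oxy]-3-[2,6-difluoro-4-(methoxymethoxy)phenyl]-1-[3,4,5-tris(benzyloxy)phenyl]propan-2-olate | CC(C)(C)[Si](C)(C)O[C@@H](c1cc(OCc2ccccc2)c(OCc2ccccc2)c(OCc2ccccc2)c1)[C@H]([O-])Cc1c(F)cc(OCOC)cc1F.[K+] | intermediate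
10 | potassium (1S,2R)-2-[(tert-butyldimethylsilyl)oxy]-3-[2,6-difluoro-4-(methoxymethoxy)phenyl]-1-[3,4,5-tris(benzyloxy)phenyl]propan-1-olate | [K+].[O-][C@@H](c1cc(OCc2ccccc2)c(OCc2ccccc2)c(OCc2ccccc2)c1)[C@H](O[Si](C)(C)C(C)(C)C)Cc1c(F)cc(OCOC)cc1F | intermediate
11 | (2S,3R)-3-[(tert-butyldimethylsilyl)oxy]-5-fluoro-7-(methoxymethoxy)-2-[3,4,5-tris(benzyloxy)phenyl]chromane | COCOc1cc(F)c2c(c1)O[C@@H](c1cc(OCc3ccccc3)c(OCc3ccccc3)c(OCc3ccccc3)c1)[C@H](O[Si](C)(C)C(C)(C)C)C2 | intermediate
12 | (2S,3R)-5-(benzyloxy)-3-[(tert-butyldimethylsilyl)oxy]-7-(methoxymethoxy)-2-[3,4,5-tris(benzyloxy)phenyl]chromane | COCOc1cc(OCc3ccccc3)c2c(c1)O[C@@H](c1cc(OCc3ccccc3)c(OCc3ccccc3)c(OCc3ccccc3)c1)[C@H](O[Si](C)(C)C(C)(C)C)C2 | intermediate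
13 | (2S,3R)-5-(benzyloxy)-2-[3,4,5-tris(benzyloxy)phenyl]chromane-3,7-diol | Oc1cc(OCc3ccccc3)c2c(c1)O[C@@H](c1cc(OCc3ccccc3)c(OCc3ccccc3)c(OCc3ccccc3)c1)[C@H](O)C2 | intermediate
14 | 3,4,5-tris(benzyloxy)benzoic acid | OC(=O)c1cc(OCc2ccccc2)c(OCc2ccccc2)c(OCc2ccccc2)c1 | starting material
15 | 3,4,5-tris(benzyloxy)benzoyl chloride | ClC(=O)c1cc(OCc2ccccc2)c(OCc2ccccc2)c(OCc2ccccc2)c1 | intermediate
16 | (2S,3R)-5-(benzyloxy)-3-hydroxy-2-[3,4,5-tris(benzyloxy)phenyl]chroman-7-yl 3,4,5-tris(benzyloxy)benzoate | O=C(Oc1cc(OCc3ccccc3)c2c(c1)O[C@@H](c1cc(OCc3ccccc3)c(OCc3ccccc3)c(OCc3ccccc3)c1)[C@H](O)C2)c1cc(OCc2ccccc2)c(OCc2ccccc2)c(OCc2ccccc2)c1 | intermediate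
17 | (2S,3R)-3,5-dihydroxy-2-(3,4,5-trihydroxyphenyl)chroman-7-yl 3,4,5-trihydroxybenzoate | O=C(Oc1cc(O)c2c(c1)O[C@@H](c1cc(O)c(O)c(O)c1)[C@H](O)C2)c1cc(O)c(O)c(O)c1 | target

**Count and risks**
Total step count: 10. Longest linear sequence: 9 steps (steps 1, 2, 3, 5, 6, 7, 8, 9, 10 from compound 1).

Steps most likely to fail:

1. Step 6. The risk is loss of ring-size selectivity: the C3 alkoxide could close a five-membered ring on the C–F carbon before or instead of the silyl transfer, or the silyl group could be lost intermolecularly. The fallback fixes the oxygen pattern before the ring closure and sets out from 8. MOMCl and i-Pr2NEt (CH2Cl2, 40 °C, no alkoxide formed) should give tert-butyl{(1S,2R)-3-[2,6-difluoro-4-(methoxymethoxy)phenyl]-2-(methoxymethoxy)-1-[3,4,5-tris(benzyloxy)phenyl]propoxy}dimethylsilane F1. TBAF in THF then removes the benzylic silyl group to give (1S,2R)-3-[2,6-difluoro-4-(methoxymethoxy)phenyl]-2-(methoxymethoxy)-1-[3,4,5-tris(benzyloxy)phenyl]propan-1-ol F2, in which only the C2 oxygen can become an alkoxide. KH and 18-crown-6 in THF should close ring C to (2S,3R)-5-fluoro-3,7-bis(methoxymethoxy)-2-[3,4,5-tris(benzyloxy)phenyl]chromane F3. BnOH and NaH in NMP at 120 °C should then give (2S,3R)-5-(benzyloxy)-3,7-bis(methoxymethoxy)-2-[3,4,5-tris(benzyloxy)phenyl]chromane F4. Methanolic HCl at 50 °C removes both acetals, and the route is rejoined at 13.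

2. Step 7. The risk is sluggish fluoride displacement on the now electron-rich ring A, with decomposition or ether cleavage under the forcing conditions. The fallback replaces nucleophilic substitution by metal-catalysed C–F activation and sets out from 11. Nickel/copper-catalysed defluoroborylation (Ni(cod)2, PCy3, CuI, CsF, B2pin2, toluene, 80 °C) should give (2S,3R)-3-[(tert-butyldimethylsilyl)oxy]-7-(methoxymethoxy)-5-(4,4,5,5-tetramethyl-1,3,2-dioxaborolan-2-yl)-2-[3,4,5-tris(benzyloxy)phenyl]chromane F5. Oxidation with NaBO3·4H2O in THF/H2O should give (2S,3R)-3-[(tert-butyldimethylsilyl)oxy]-7-(methoxymethoxy)-2-[3,4,5-tris(benzyloxy)phenyl]chroman-5-ol F6. Benzylation (BnBr, K2CO3, DMF) returns to the route at 12.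

3. Step 9. The risk is loss of chemoselectivity, with acylation of the C3 hydroxyl as well as, or instead of, the C7 phenol. The fallback blocks O3 and sets out from 13. Excess TBSCl with imidazole in DMF should give (2S,3R)-5-(benzyloxy)-3,7-bis[(tert-butyldimethylsilyl)oxy]-2-[3,4,5-tris(benzyloxy)phenyl]chromane F7. K2CO3 in MeOH/THF at 0 °C cleaves only the aryl silyl ether to give (2S,3R)-5-(benzyloxy)-3-[(tert-butyldimethylsilyl)oxy]-2-[3,4,5-tris(benzyloxy)phenyl]chroman-7-ol F8. Acylation with acid chloride 15 (Et3N, DMAP, CH2Cl2) should give (2S,3R)-5-(benzyloxy)-3-[(tert-butyldimethylsilyl)oxy]-2-[3,4,5-tris(benzyloxy)phenyl]chroman-7-yl 3,4,5-tris(benzyloxy)benzoate F9. HF·pyridine in THF removes the silyl ether, and the route is rejoined at 16.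

**Further compounds**
F1 | step 6 | tert-butyl{(1S,2R)-3-[2,6-difluoro-4-(methoxymethoxy)phenyl]-2-(methoxymethoxy)-1-[3,4,5-tris(benzyloxy)phenyl]propoxy}dimethylsilane | CC(C)(C)[Si](C)(C)O[C@@H](c1cc(OCc2ccccc2)c(OCc2ccccc2)c(OCc2ccccc2)c1)[C@H](OCOC)Cc1c(F)cc(OCOC)cc1F
F2 | step 6 | (1S,2R)-3-[2,6-difluoro-4-(methoxymethoxy)phenyl]-2-(methoxymethoxy)-1-[3,4,5-tris(benzyloxy)phenyl]propan-1-ol | O[C@@H](c1cc(OCc2ccccc2)c(OCc2ccccc2)c(OCc2ccccc2)c1)[C@H](OCOC)Cc1c(F)cc(OCOC)cc1F
F3 | step 6 | (2S,3R)-5-fluoro-3,7-bis(methoxymethoxy)-2-[3,4,5-tris(benzyloxy)phenyl]chromane | COCOc1cc(F)c2c(c1)O[C@@H](c1cc(OCc3ccccc3)c(OCc3ccccc3)c(OCc3ccccc3)c1)[C@H](OCOC)C2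
F4 | step 6 | (2S,3R)-5-(benzyloxy)-3,7-bis(methoxymethoxy)-2-[3,4,5-tris(benzyloxy)phenyl]chromane | COCOc1cc(OCc3ccccc3)c2c(c1)O[C@@H](c1cc(OCc3ccccc3)c(OCc3ccccc3)c(OCc3ccccc3)c1)[C@H](OCOC)C2
F5 | step 7 | (2S,3R)-3-[(tert-butyldimethylsilyl)oxy]-7-(methoxymethoxy)-5-(4,4,5,5-tetramethyl-1,3,2-dioxaborolan-2-yl)-2-[3,4,5-tris(benzyloxy)phenyl]chromane | COCOc1cc(B3OC(C)(C)C(C)(C)O3)c2c(c1)O[C@@H](c1cc(OCc3ccccc3)c(OCc3ccccc3)c(OCc3ccccc3)c1)[C@H](O[Si](C)(C)C(C)(C)C)C2
F6 | step 7 | (2S,3R)-3-[(tert-butyldimethylsilyl)oxy]-7-(methoxymethoxy)-2-[3,4,5-tris(benzyloxy)phenyl]chroman-5-ol | COCOc1cc(O)c2c(c1)O[C@@H](c1cc(OCc3ccccc3)c(OCc3ccccc3)c(OCc3ccccc3)c1)[C@H](O[Si](C)(C)C(C)(C)C)C2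
F7 | step 9 | (2S,3R)-5-(benzyloxy)-3,7-bis[(tert-butyldimethylsilyl)oxy]-2-[3,4,5-tris(benzyloxy)phenyl]chromane | CC(C)(C)[Si](C)(C)Oc1cc(OCc3ccccc3)c2c(c1)O[C@@H](c1cc(OCc3ccccc3)c(OCc3ccccc3)c(OCc3ccccc3)c1)[C@H](O[Si](C)(C)C(C)(C)C)C2
F8 | step 9 | (2S,3R)-5-(benzyloxy)-3-[(tert-butyldimethylsilyl)oxy]-2-[3,4,5-tris(benzyloxy)phenyl]chroman-7-ol | Oc1cc(OCc3ccccc3)c2c(c1)O[C@@H](c1cc(OCc3ccccc3)c(OCc3ccccc3)c(OCc3ccccc3)c1)[C@H](O[Si](C)(C)C(C)(C)C)C2
F9 | step 9 | (2S,3R)-5-(benzyloxy)-3-[(tert-butyldimethylsilyl)oxy]-2-[3,4,5-tris(benzyloxy)phenyl]chroman-7-yl 3,4,5-tris(benzyloxy)benzoate | O=C(Oc1cc(OCc3ccccc3)c2c(c1)O[C@@H](c1cc(OCc3ccccc3)c(OCc3ccccc3)c(OCc3ccccc3)c1)[C@H](O[Si](C)(C)C(C)(C)C)C2)c1cc(OCc2ccccc2)c(OCc2ccccc2)c(OCc2ccccc2)c1
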